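- A ratio of two rates gives the late excess of right-handed substrate among what is left of the two substrates. On top stands the take rate, the share of the remaining substrate turned into left-handed product per day; below stands the racemization rate, at which racemization closes the gap between the substrates.
- Each point of left-handed product widens that gap by a point, while racemization, pseudo-first-order in the substrates, closes it in proportion to the gap and to the racemization catalyst. Where the two balance, gap over remaining substrate equals take rate over racemization rate. We neglect the right-handed product, which the runs don't read.

| setting | Friday's | Sunday's | Monday's | oak | cedar |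
|---|---|---|---|---|---|
| left-handed substrate | 0.069 M | 0.069 M | 0.069 M | 0.069 M | 0.069 M |
| right-handed substrate | 0.069 M | 0.069 M | 0.069 M | 0.069 M | 0.069 M |
| gas | 6 mM (held) | 6 mM (held) | 6 mM (held) | 6.0 mM (held) | 6.0 mM (held) |
| free catalyst | 14 mM | 14 mM | 14 mM | 14 mM | 14 mM |
| racemization catalyst | 0.059 mM | 0.083 mM | 0.11 mM | 0.14 mM | 0.050 mM |
| remark | run made earlier | run made earlier | run made earlier |  |  |
| time |  |  |  | 10 d | 10 d |

| run | time / d | right-handed substrate / % | left-handed substrate / % | left-handed product / % |
|---|---|---|---|---|
| Friday's | 0.833 | 47 | 38 | 16 |
| Friday's | 2.50 | 40 | 28 | 33 |
| Friday's | 5.00 | 32 | 24 | 40 |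
| Friday's | 8.00 | 25 | 18 | 46 |
| Friday's | 10.0 | 21 | 22 | 48 |
| Sunday's | 0.833 | 48 | 38 | 17 |
| Sunday's | 2.50 | 39 | 25 | 30 |
| Sunday's | 5.00 | 33 | 23 | 36 |
| Sunday's | 8.00 | 25 | 25 | 47 |
| Sunday's | 10.0 | 24 | 19 | 49 |
| Monday's | 2.08 | 36 | 32 | 30 |
| Monday's | 4.00 | 33 | 24 | 35 |
| Monday's | 6.00 | 29 | 27 | 47 |
| Monday's | 8.00 | 22 | 24 | 48 |
| Monday's | 10.0 | 20 | 20 | 56 |

(scatter of a reading: 2 percentage points)

- free catalyst is single-handed; left-handed substrate and right-handed substrate are mirror images of each other, charged as a racemate, each of them at the stated concentration
- at the start none of reagent is dissolved
- what was read earlier has a scatter of 2 percentage points, one standard deviation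
- on the list of suspects stand: reagent + free catalyst + left-handed substrate -> free catalyst + left-handed product; reagent + free catalyst + right-handed substrate -> free catalyst + right-handed product; left-handed substrate + racemization catalyst <-> right-handed substrate + racemization catalyst; 2 free catalyst -> spent catalyst; gas <-> reagent
- an excess is the difference of the two amounts in percent of their sum
- an excess is below zero if the other one leads

- which one finishes higher in excess of right-handed substrate over left-handed substrate among what is left of the two ("neither" within 2 percentage points) (oak / cedar / neither)
- excess of right-handed substrate over left-handed substrate among what is left of the two at the end, oak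
- excess of right-handed substrate over left-handed substrate among what is left of the two at the end, cedar

- Friday's run gives the racemization rate: from 2.50 d to 10.0 d, the product gained plus the fall of the gap, divided by the area under the gap, reads 0.523 /d.
- The last interval of the three runs gives the take rate: product gained per day over the substrate remaining reads 0.0476 /d. Oak and cedar charge the same free catalyst and gas, so we use it for both.
- The racemization rate scales with its catalyst, so we carry one amount, the balance concentration, the racemization catalyst at which the two rates are equal: 0.00537 mM. For the end of oak and of cedar, we estimate the excess as this amount over the amount charged.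
- The balance can be used in cedar because the gap's half-life there, 1.56 d, is shorter than the 10 d of the run.
- Our reckoning, with the scatter of the readings in it, gives 3.83 % for oak and 10.7 % for cedar.
- The forecast argues: “Late excess is roughly source/(racemization rate + k)”. After shading its estimate down, it says cedar finishes higher, with 3 % for oak and 11 % for cedar. These values differ from ours, but the two flasks stand in the same order.

- The flask gives 2.50 % for oak and 8.79 % for cedar, so cedar finishes higher.

    reagent + free catalyst + left-handed substrate → free catalyst + left-handed product (k = 4100 /M²/h)
    reagent + free catalyst + right-handed substrate → free catalyst + right-handed product (k = 270 /M²/h)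
    left-handed substrate + racemization catalyst ⇌ right-handed substrate + racemization catalyst, rate k3*[racemization catalyst]*[left-handed substrate] forward; the back reaction follows from the equilibrium constant (k = 180 /M/h)
    2 free catalyst → spent catalyst (k = 20.0 /M/h)
    gas ⇌ reagent, rate k5*(csat - [reagent]) (kL = 0.400 /h)

- In oak, racemization carried a net 23.5 % of the two substrates charged together from right-handed to left-handed by the end. In the flask like cedar but with 2.0 × 10⁻⁴ M of racemization catalyst, the balance concentration gives 2.68 %, and that flask ends at 1.70 %.

(Readings and results are calculated on assumed constants, and the scatter is random.)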